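**Retrosynthetic overview**
- Target ⇒ ketal hydrolysis of its 3,19-acetonide; the equatorial (7R) carbinol ⇒ Luche reduction of the 8(17)-en-7-one ⇒ oxidation of the axial (7S) allylic alcohol.
- Key bond, C7–O ⇒ SeO2 ene reaction followed by [2,3]-sigmatropic rearrangement of the allylseleninic acid on the 8(17)-alkene of 14-deoxyandrographolide acetonide.
- α-Alkylbutenolide ⇒ SN2' hydride reduction of the 14-acetate ⇒ (−)-andrographolide (ketalisation and acetylation in one pot).
- Ring order: rings A and B (trans-decalin) and the lactone ring arrive intact in andrographolide together with C3, C4, C5, C9 and C10. Only a temporary 1,3-dioxane is closed (first step) and opened (last step); C7 is set under control of the bought centres.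

Assumption: (−)-andrographolide, the bulk diterpenoid of Andrographis paniculata, is taken as the commercial starting material, and ent-labdane numbering (C1–C20) is used; in the target the 7-OH is equatorial, syn to the C10 methyl, which is (7R).

**Step 1**
Reactants: 1 (−)-andrographolide
Product: 3 14-O-acetyl-3,19-O-isopropylideneandrographolide, via acetonide 2 (not isolated)
Conditions: 2,2-dimethoxypropane (3 equiv), pyridinium p-toluenesulfonate (PPTS, 5 mol %), CH2Cl2, 40 °C, 2 h; then Et3N (6 equiv), Ac2O (4 equiv), 4-(dimethylamino)pyridine (DMAP, 5 mol %), 0 °C → rt, 2 h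
Reagents that add atoms: 2,2-dimethoxypropane, COC(C)(C)OC; acetic anhydride, CC(=O)OC(C)=O
Why: Acid-catalysed transketalisation closes the six-membered 1,3-dioxane across the C3/C19 1,3-diol, which leaves the allylic C14 hydroxyl as the only free alcohol for DMAP-catalysed O-acetylation (turning this Morita–Baylis–Hillman-type carbinol into a leaving group), and no stereocentre is touched.

**Step 2**
Reactants: 3 14-O-acetyl-3,19-O-isopropylideneandrographolide
Product: 4 3,19-O-isopropylidene-14-deoxyandrographolide
Conditions: NaBH4 (1.2 equiv), THF–MeOH 10:1, −20 → 0 °C, 30 min; aq. NH4Cl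
Reagents that add atoms: none
Why: SN2' reduction of a Morita–Baylis–Hillman-type acetate: hydride adds in conjugate fashion to C12 of the α-alkylidene lactone and the enolate expels the C14 acetate (E1cB), which gives the endocyclic α-alkylbutenolide, removes the C14 stereocentre on purpose and leaves the isolated 8(17)-alkene, the ketal and the five ring stereocentres alone.

**Step 3**
Reactants: 4 3,19-O-isopropylidene-14-deoxyandrographolide
Product: 7 (7S)-7-hydroxy-3,19-O-isopropylidene-14-deoxyandrographolide, via allylseleninic acid 5 (not isolated), via selenoxylate ester 6 (not isolated)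
Conditions: SeO2 (0.5 equiv, turned over by the hydroperoxide), t-BuOOH (5.5 M in decane, 2.5 equiv), CH2Cl2, 0 °C → rt, 16 h; aq. Na2S2O3–NaHCO3
Reagents that add atoms: selenium dioxide, O=[Se]=O (oxygen carrier); tert-butyl hydroperoxide, CC(C)(C)OO (terminal oxygen source that re-forms SeO2)
Why: Riley allylic oxidation run catalytically in SeO2: an ene reaction on the electron-rich 1,1-disubstituted 8(17)-alkene (the electron-poor butenolide alkene is inert, and the ring CH2 at C7 is preferred over the hindered methine C9) takes the axial H-7 to give 5, whose [2,3]-sigmatropic rearrangement forms the C7–O bond on that same axial face (anti to the C10 methyl, under control of the bought ring-fusion centres) and restores the exocyclic methylene, so that hydrolysis of 6 gives the axial (7S) alcohol.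

**Step 4**
Reactants: 7 (7S)-7-hydroxy-3,19-O-isopropylidene-14-deoxyandrographolide
Product: 8 7-oxo-3,19-O-isopropylidene-14-deoxyandrographolide
Conditions: Dess–Martin periodinane (1.3 equiv), NaHCO3 (5 equiv), CH2Cl2, 0 °C → rt, 1 h
Reagents that add atoms: none
Why: Dess–Martin oxidation of the only free hydroxyl under buffered, non-enolising conditions, which needs no overlap of the equatorial C7–H with the alkene π-system as MnO2 would, deliberately erases the wrongly configured C7 centre and keeps the exocyclic enone from drifting to the tetrasubstituted 8(9)-isomer.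

**Step 5**
Reactants: 8 7-oxo-3,19-O-isopropylidene-14-deoxyandrographolide
Product: 9 (7R)-7-hydroxy-3,19-O-isopropylidene-14-deoxyandrographolide
Conditions: NaBH4 (1.1 equiv), CeCl3·7H2O (1.2 equiv), MeOH, −78 °C, 30 min; aq. NH4Cl
Reagents that add atoms: none
Why: Luche reduction gives clean 1,2-reduction of the enone (no conjugate reduction of the enone or of the butenolide at −78 °C), and the small hydride adds along the axial trajectory past H-5 and H-9, anti to the axial C10 methyl, so the new hydroxyl ends up equatorial, i.e. (7R), by substrate control from the bought stereocentres.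

**Step 6**
Reactants: 9 (7R)-7-hydroxy-3,19-O-isopropylidene-14-deoxyandrographolide
Product: 10 (7R)-7-hydroxy-14-deoxyandrographolide (target)
Conditions: AcOH–H2O 7:3, rt, 1 h; evaporate with toluene
Reagents that add atoms: none
Why: Acid-catalysed hydrolysis of the 1,3-dioxane ketal in aqueous acetic acid frees the C3/C19 diol under conditions too mild to ionise the allylic alcohol, isomerise the exocyclic alkene or open the butenolide, and no stereocentre is affected.

**Compound list**
1 | (−)-andrographolide: ent-labdane with 3-OH, 19-OH (CH2OH on C4), 14-OH, 8(17)-exocyclic methylene and (12E)-alkylidene 16,15-olide; (3R,4R,5S,9R,10S,14S) | C=C1CC[C@@H]2[C@](C)(CO)[C@H](O)CC[C@@]2(C)[C@@H]1C/C=C1\[C@H](O)COC1=O | starting material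
2 | 3,19-O-isopropylideneandrographolide (2,2-dimethyl-1,3-dioxane across O3 and O19; all centres as in 1) | C=C1CC[C@@H]2[C@](C)(CO3)[C@H](OC3(C)C)CC[C@@]2(C)[C@@H]1C/C=C1\[C@H](O)COC1=O | intermediate
3 | 14-O-acetyl-3,19-O-isopropylideneandrographolide (14S acetate; all centres as in 1) | C=C1CC[C@@H]2[C@](C)(CO3)[C@H](OC3(C)C)CC[C@@]2(C)[C@@H]1C/C=C1\[C@H](OC(C)=O)COC1=O | intermediate
4 | 3,19-O-isopropylidene-14-deoxyandrographolide (C12 is CH2, butenolide alkene C13=C14; ring centres as in 1) | C=C1CC[C@@H]2[C@](C)(CO3)[C@H](OC3(C)C)CC[C@@]2(C)[C@@H]1CCC1=CCOC1=O | intermediate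
5 | allylseleninic acid: ene adduct of 4 with C17–Se(=O)OH and the ring alkene at C7=C8 | O[Se](=O)CC1=CC[C@@H]2[C@](C)(CO3)[C@H](OC3(C)C)CC[C@@]2(C)[C@@H]1CCC1=CCOC1=O | intermediate
6 | selenoxylate ester (ester of divalent selenium): (7S) C7–O–Se–OH derivative of 7, exocyclic methylene restored | C=C1[C@@H](O[Se]O)C[C@@H]2[C@](C)(CO3)[C@H](OC3(C)C)CC[C@@]2(C)[C@@H]1CCC1=CCOC1=O | intermediate
7 | (7S)-7-hydroxy-3,19-O-isopropylidene-14-deoxyandrographolide (7-OH axial, anti to the C10 methyl, syn to H-5 and H-9) | C=C1[C@@H](O)C[C@@H]2[C@](C)(CO3)[C@H](OC3(C)C)CC[C@@]2(C)[C@@H]1CCC1=CCOC1=O | intermediate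
8 | 7-oxo-3,19-O-isopropylidene-14-deoxyandrographolide (8(17)-en-7-one) | C=C1C(=O)C[C@@H]2[C@](C)(CO3)[C@H](OC3(C)C)CC[C@@]2(C)[C@@H]1CCC1=CCOC1=O | intermediate
9 | (7R)-7-hydroxy-3,19-O-isopropylidene-14-deoxyandrographolide (7-OH equatorial, syn to the C10 methyl) | C=C1[C@H](O)C[C@@H]2[C@](C)(CO3)[C@H](OC3(C)C)CC[C@@]2(C)[C@@H]1CCC1=CCOC1=O | intermediate
10 | (7R)-7-hydroxy-14-deoxyandrographolide, i.e. 3,7,19-trihydroxy-ent-labda-8(17),13-dien-16,15-olide; (3R,4R,5S,7R,9S,10S), where the C9 descriptor reads S only because C8 gains priority and the geometry is that of 1 | C=C1[C@H](O)C[C@@H]2[C@](C)(CO)[C@H](O)CC[C@@]2(C)[C@@H]1CCC1=CCOC1=O | target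

**Step count**
Total: 6 steps from 1. Longest linear sequence: 6 steps (fully linear).

**Steps most likely to fail** (route order; by concern: step 3, then step 2, then step 5)

Step 2 is at risk because hydride must add in conjugate fashion before the basic medium simply eliminates the acetate to the 11,12-didehydro diene, and it must not go on to reduce the new butenolide. The fallback sets out from 2, isolated after the ketalisation of step 1 instead of being acetylated, and comes back at 4 by a reductive 1,3-transposition of the allylic alcohol. Mitsunobu reaction with 2-nitrobenzenesulfonylhydrazide (PPh3, DEAD, THF, −30 °C) gives, with inversion at C14, the N-sulfonylhydrazine F1. On warming to 23 °C this loses 2-nitrobenzenesulfinic acid to give the allylic diazene F2, which expels N2 through a retro-ene hydrogen shift that puts H on C12 and the alkene at C13=C14, i.e. 4, with no hydride reagent in the flask.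

Step 3 is at risk of incomplete conversion and partial ketal loss; over-oxidation to 8 is harmless, since that material is pooled into the product of step 4. The fallback sets out from 4 and comes back at 7 with stoichiometric arylselenium in place of a direct C–H oxidation. Ene-type chlorination with hypochlorous acid (Ca(OCl)2, solid CO2, CH2Cl2–H2O, 0 °C) touches only the electron-rich alkene and gives the transposed allylic chloride F3 (17-chloro, 7-ene). PhSeNa (from PhSeSePh and NaBH4, EtOH, 0 °C) displaces chloride to give the allyl phenyl selenide F4. H2O2–pyridine (CH2Cl2, 0 °C) gives the allyl selenoxide F5, whose [2,3]-sigmatropic shift delivers oxygen to C7 as the selenenate ester F6, and this is hydrolysed in the flask to 7.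

Step 5 is at risk from the facial selectivity of the hydride and from the lability of exocyclic enone 8, which can isomerise to the 8(9)-enone before it is reduced. The fallback sets out from 7 and comes back at 9 without passing through 8. Mitsunobu inversion of the axial alcohol with 4-nitrobenzoic acid (PPh3, DIAD, toluene, 0 °C → rt) gives the equatorial (7R) 4-nitrobenzoate F7, and brief methanolysis (K2CO3, MeOH, 0 °C) releases 9.

**Further compounds**
F1 | step 2 | (14R)-14-deoxy-14-[1-(2-nitrophenylsulfonyl)hydrazin-1-yl]-3,19-O-isopropylideneandrographolide (N-sulfonylhydrazine) | C=C1CC[C@@H]2[C@](C)(CO3)[C@H](OC3(C)C)CC[C@@]2(C)[C@@H]1C/C=C1\[C@@H](N(N)S(=O)(=O)c2ccccc2[N+](=O)[O-])COC1=O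
F2 | step 2 | (14R)-14-deoxy-14-diazenyl-3,19-O-isopropylideneandrographolide (allylic diazene) | C=C1CC[C@@H]2[C@](C)(CO3)[C@H](OC3(C)C)CC[C@@]2(C)[C@@H]1C/C=C1\[C@@H](N=N)COC1=O
F3 | step 3 | 17-chloro isomer of 4 with the ring alkene at C7=C8 (allylic chloride) | ClCC1=CC[C@@H]2[C@](C)(CO3)[C@H](OC3(C)C)CC[C@@]2(C)[C@@H]1CCC1=CCOC1=O
F4 | step 3 | 17-phenylselanyl analogue of F3 (allyl phenyl selenide) | c1ccccc1[Se]CC1=CC[C@@H]2[C@](C)(CO3)[C@H](OC3(C)C)CC[C@@]2(C)[C@@H]1CCC1=CCOC1=O
F5 | step 3 | Se-oxide of F4 (allyl selenoxide, selenium centre undefined) | O=[Se](c1ccccc1)CC1=CC[C@@H]2[C@](C)(CO3)[C@H](OC3(C)C)CC[C@@]2(C)[C@@H]1CCC1=CCOC1=O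
F6 | step 3 | (7S)-7-O-phenylselanyl derivative of 7 (selenenate ester) | C=C1[C@@H](O[Se]c2ccccc2)C[C@@H]2[C@](C)(CO3)[C@H](OC3(C)C)CC[C@@]2(C)[C@@H]1CCC1=CCOC1=O
F7 | step 5 | (7R)-7-O-(4-nitrobenzoyl) derivative of 9 (4-nitrobenzoate) | C=C1[C@H](OC(=O)c2ccc(cc2)[N+](=O)[O-])C[C@@H]2[C@](C)(CO3)[C@H](OC3(C)C)CC[C@@]2(C)[C@@H]1CCC1=CCOC1=O
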